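We want the target in the flask at the end of the run, and the change that adds most to it.

    starting material + partner ⇌ target (K1 = 120 L mol⁻¹, k1 = 0.0058 L mol⁻¹ s⁻¹)
    second substrate + partner ⇌ second product (K2 = 2.8 L mol⁻¹, k2 = 0.0022 L mol⁻¹ s⁻¹)
    solid reagent ⇌ partner, rate k3*(cs3 - [partner]) while solid is left; crystals form when [partner] > cs3 (cs3 = 0.18 M, k3 = 0.0029 s⁻¹)

starting material 0.25 M; second substrate 0.500 M; solid reagent 0.625 M; time 8.0 min

- north-west: doubling the solubility in step 3, all else as stated
- north: doubling the dissolution coefficient of step 3, all else as stated

- given per volume of solution although it is solid: solid reagent
- at the start none of the solid reagent is in solution
- run time (flask): 8.0 min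

* target at 8.0 min, in percent of the starting material charged
* the change that raises the amount of target at 8.0 min, in percent of the starting material charged most ("none" if none brings more than 2 percentage points) (north-west / north / none)
* amount of target at 8.0 min, in percent of the starting material charged, after north-west

- Fastest rung, partner: dissolution feeds it with coefficient 0.0029 s⁻¹, while the two substrates, held near their charges, draw it off pseudo-first-order at 0.00145 s⁻¹ and 0.00110 s⁻¹. So [partner] climbs with a time of 3.06 min, shorter than the run.
- It climbs towards 0.0958 M, the standing level of partner: solubility times dissolution coefficient, over the sum of that coefficient and both draws. That is about half of saturation.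
- Next rung, starting material: at the standing level its lifetime is 30.0 min, longer than the run, so its fall is a small correction. We strike the backward runs from our reckoning and take the exponent as forward constant times standing level times the run less its lag: 17.2%. The correction turns this into 15.8% target.
- Last rung, solid reagent: a solution kept empty would take 0.251 M by the end, and the 0.625 M charged is more than that. The charge is also more than twice that amount, so solid lasts the run under either change.
- North-west lifts the standing level to 0.192 M at the same lag, which gives 29.1%. North lifts it to 0.125 M with a climb time of 2.00 min, which gives 23.1%. We therefore pick north-west, with a gain of 13 percentage points against 7.3 points.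
- The forecast gives 16.1%, north-west and 30%, holding that “Doubling the solubility roughly doubles the partner level throughout”.
- The flask gives 16.0%, and north-west adds 14 points, reaching 29.8%. Partner in the flask reads 0.0940 M at 8.00 min, near the standing level of 0.0958 M. The same flask left until 15 min has the exponent 39.9%, which the correction turns into 32.9%; that flask holds 34.3% target.

The constants used here are assumed; the rest is arithmetic.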